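**Plan**
1. Retrosynthetic cuts, in order: the 7-O-benzyl helper; C2–C1′ between pyranone ring C and anisyl ring B; O1–C2 and C2–C3 of ring C (back to an o-hydroxyacetophenone plus a one-carbon unit); C4a–C4 (acetyl) and C7–O on ring A, back to 1,2,4,5-tetramethoxybenzene.
2. Forward: ring A is bought, and its two equivalent C–H bonds become C7–OH (lithiation/borylation/oxidation) and C4a–acetyl. The mirror plane through C7 and C4a makes the two OMe groups ortho to the acetyl identical, so chelation-controlled loss of one methyl can give only one product and fixes the 5,6,8-OMe/8a-OH pattern. Ring C is then closed by the enaminone method and ring B is joined last.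
3. Key event: polarity reversal at C2. The β-carbon of the C2=C3–C4=O enone is an electrophile by nature. It is zincated at its C–H bond and joined under Pd(0) to the equally electrophilic C–I carbon of 4-iodoanisole, with no halogen or leaving group on the chromone.
4. Enabling feature: C2–H of ring C lies next to O1 and is the most acidic C–H. C5 to C8 of ring A all carry oxygen, so no aryl C–H competes. The peri pocket between 5-OMe and C4=O keeps metal cations away from C3. The acidic 7-OH is masked as a benzyl ether and freed in the last step.
5. Stereochemistry: the target is planar and achiral (no stereocentre, axis or E/Z element), so nothing has to be set.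

Key step: step 5

Remark: the SMILES holds no stereogenic element, so "single enantiomer" is read as the one achiral compound; 1,2,4,5-tetramethoxybenzene, 4-iodoanisole and TMPZnCl·LiCl solution are taken as commercial.

Step 1
Reactants: 1 1,2,4,5-tetramethoxybenzene
Product: 4 2,3,5,6-tetramethoxyphenol, via aryllithium 2 (not isolated), via dimethyl arylboronate 3 (not isolated)
Conditions: n-BuLi (1.1 equiv), THF, 0 °C → rt; B(OMe)3, −78 °C → rt; AcOH, 30% aq H2O2, 0 °C → rt
Reagents that add atoms: hydrogen peroxide, OO (phenol oxygen of 4); n-butyllithium, [Li]CCCC (Li of 2 only); trimethyl borate, COB(OC)OC (B(OMe)2 of 3 only)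
Why: Directed ortho-metalation takes one of the two equivalent C–H bonds, each flanked by two OMe groups, and the borylation/peroxide oxidation sequence (1,2-aryl shift from B to O) turns C–Li into C–OH without forming a stereocentre.

Step 2
Reactants: 4 2,3,5,6-tetramethoxyphenol
Product: 6 1-(2,4-dihydroxy-3,5,6-trimethoxyphenyl)ethanone, via tetramethoxy ketone 5 (not isolated)
Conditions: AlCl3 (3.5 equiv), CH2Cl2, 0 °C; AcCl (1.1 equiv), 0 °C → rt; ice/2 M HCl
Reagents that add atoms: acetyl chloride, CC(=O)Cl
Why: Friedel–Crafts acetylation can only strike the single free ring position (para to the OH, flanked by two OMe), and AlCl3 held in a six-membered chelate between the new C=O and one of the two symmetry-equivalent ortho-OMe groups then cleaves that one ether (chelation-controlled ortho-demethylation), the resulting aluminium chelate shielding the second ortho-OMe.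

Step 3
Reactants: 6 1-(2,4-dihydroxy-3,5,6-trimethoxyphenyl)ethanone
Product: 7 1-[4-(benzyloxy)-2-hydroxy-3,5,6-trimethoxyphenyl]ethanone
Conditions: BnBr (1.05 equiv), K2CO3 (1.1 equiv), acetone, reflux
Reagents that add atoms: benzyl bromide, BrCc1ccccc1
Why: Williamson etherification should pick the 4-OH, which is free and the more acidic one (para to the acetyl group), whereas the 2-OH is locked in a hydrogen bond to the C=O and stays unalkylated with one equivalent of halide and a weak base.

Step 4
Reactants: 7 1-[4-(benzyloxy)-2-hydroxy-3,5,6-trimethoxyphenyl]ethanone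
Product: 9 7-(benzyloxy)-5,6,8-trimethoxy-4H-chromen-4-one, via enaminone 8 (not isolated)
Conditions: DMF-DMA (2 equiv), toluene, 100 °C; concentrate; conc. HCl, CH2Cl2, rt → 40 °C
Reagents that add atoms: N,N-dimethylformamide dimethyl acetal, COC(OC)N(C)C
Why: Condensation of the acetyl CH3 with the amide acetal gives the push–pull enaminone, and acid then triggers addition of the 2-OH to the β-carbon and loss of dimethylamine (enaminone route to 2,3-unsubstituted chromones), which closes ring C and leaves C2–H free for the next step.

Step 5
Reactants: 9 7-(benzyloxy)-5,6,8-trimethoxy-4H-chromen-4-one; 10 4-iodoanisole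
Product: 12 7-(benzyloxy)-4′,5,6,8-tetramethoxyflavone, via C2-zinc chromone 11 (not isolated)
Conditions: TMPZnCl·LiCl (1.3 equiv), THF, 25 °C; then 10 (1.1 equiv), Pd(dba)2 (3 mol %), P(2-furyl)3 (6 mol %), 25 → 50 °C
Reagents that add atoms: TMPZnCl·LiCl, CC1(C)CCCC(C)(C)N1[Zn]Cl.[Li+].[Cl-] (ZnCl of 11 only; none of its atoms stay in 12)
Why: The hindered zinc amide removes the C2–H proton of ring C to give the C2–ZnCl species 11, so that the β-carbon of the C2=C3–C4=O enone, by nature an electrophile, becomes the nucleophilic partner (polarity reversal), and Pd(0) then runs the Negishi cycle of oxidative addition into the C–I bond of 10, transmetalation from 11 and reductive elimination, which forms the C2–C1′ bond. The closest known reaction type is the C2-selective zincation of chromones with LiCl-solubilised TMP-zinc chloride followed by Pd-catalysed arylation with aryl iodides, an established entry to flavones. No ring is closed and no stereocentre arises, since both termini of the new bond are sp2 carbons of a planar, achiral product. The step needs C2 over C3 selectivity, which is secured because C2–H lies next to O1 and is the most acidic C–H, no MgCl2 or BF3 is present that would bind C4=O and steer the base to C3, and the peri pocket between 5-OMe and C4=O holds Li+ or Zn2+ on the carbonyl lone pair that points away from C3. It also needs chemoselectivity, which is given because ring A (C5 to C8) has no C–H left, the 7-OH is masked as its benzyl ether, the OCH3 and OCH2Ph hydrogens are out of reach of this mild base, and the covalent C–Zn bond neither adds to C4=O nor opens ring C, a C2 anion having no β-leaving group. Both partners are as simple as they can be, an unhalogenated chromone and a commodity aryl iodide, and the whole of ring B arrives in one flask on the finished A/C core.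

Step 6
Reactants: 12 7-(benzyloxy)-4′,5,6,8-tetramethoxyflavone
Product: 13 7-hydroxy-4′,5,6,8-tetramethoxyflavone
Conditions: H2 (1 atm), 10% Pd/C, EtOAc/MeOH, rt
Reagents that add atoms: none
Why: Catalytic hydrogenolysis of the benzylic C–O bond frees the 7-OH under neutral conditions that should leave the four methyl ethers and the conjugated C2=C3 bond of the flavone untouched when the uptake is stopped after one equivalent.

**Compound list**
1 | 1,2,4,5-tetramethoxybenzene | COc1cc(OC)c(OC)cc1OC | starting material
2 | (2,3,5,6-tetramethoxyphenyl)lithium | [Li]c1c(OC)c(OC)cc(OC)c1OC | intermediate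
3 | dimethyl (2,3,5,6-tetramethoxyphenyl)boronate | COB(OC)c1c(OC)c(OC)cc(OC)c1OC | intermediate
4 | 2,3,5,6-tetramethoxyphenol | COc1cc(OC)c(OC)c(O)c1OC | intermediate
5 | 1-(4-hydroxy-2,3,5,6-tetramethoxyphenyl)ethanone (present as its aluminium complex) | CC(=O)c1c(OC)c(OC)c(O)c(OC)c1OC | intermediate
6 | 1-(2,4-dihydroxy-3,5,6-trimethoxyphenyl)ethanone | CC(=O)c1c(O)c(OC)c(O)c(OC)c1OC | intermediate
7 | 1-[4-(benzyloxy)-2-hydroxy-3,5,6-trimethoxyphenyl]ethanone | CC(=O)c1c(O)c(OC)c(OCc2ccccc2)c(OC)c1OC | intermediate
8 | (E)-1-[4-(benzyloxy)-2-hydroxy-3,5,6-trimethoxyphenyl]-3-(dimethylamino)prop-2-en-1-one | CN(C)/C=C/C(=O)c1c(O)c(OC)c(OCc2ccccc2)c(OC)c1OC | intermediate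
9 | 7-(benzyloxy)-5,6,8-trimethoxy-4H-chromen-4-one | O=c1ccoc2c(OC)c(OCc3ccccc3)c(OC)c(OC)c12 | intermediate
10 | 4-iodoanisole | COc1ccc(I)cc1 | starting material
11 | [7-(benzyloxy)-5,6,8-trimethoxy-4-oxo-4H-chromen-2-yl]zinc chloride | Cl[Zn]c1cc(=O)c2c(OC)c(OC)c(OCc3ccccc3)c(OC)c2o1 | intermediate
12 | 7-(benzyloxy)-4′,5,6,8-tetramethoxyflavone | COc1ccc(-c2cc(=O)c3c(OC)c(OC)c(OCc4ccccc4)c(OC)c3o2)cc1 | intermediate
13 | 7-hydroxy-4′,5,6,8-tetramethoxyflavone | COc1ccc(-c2cc(=O)c3c(OC)c(OC)c(O)c(OC)c3o2)cc1 | target

Total step count: 6. Longest linear sequence: 6 (steps 1 to 6 from compound 1; compound 10 is bought).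

**Steps most likely to fail**

Step 5. The electron-rich ring A lowers the acidity of C2–H, so metalation may be slow. It may also drift to C3 through carbonyl-directed deprotonation, or the crowded zinc reagent may transmetalate sluggishly and be lost by protonation. The fallback uses the natural polarity of C2, sets out from 9 and comes back at 12. Pd(II)-catalysed conjugate addition of 4-methoxyphenylboronic acid (Pd(OCOCF3)2, 2,2′-bipyridine, AcOH/THF/H2O, 60 °C) can deliver the aryl group only to the β-carbon. It should give racemic 7-(benzyloxy)-4′,5,6,8-tetramethoxyflavanone F1. Dehydrogenation with catalytic I2 in DMSO at 120 °C then restores the C2=C3 bond.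

Step 2. Aluminium bound at the 4-oxygen may strip further methyl ethers next to it, and the very electron-rich phenol may degrade under the Lewis acid. The fallback avoids electrophilic acylation of a free phenol, sets out from 4 and comes back at 7.
- Benzylation (BnBr, K2CO3, DMF) should give 3-(benzyloxy)-1,2,4,5-tetramethoxybenzene F2.
- NBS in MeCN at 0 °C brominates the only free position to give 1-(benzyloxy)-4-bromo-2,3,5,6-tetramethoxybenzene F3.
- Bromine–lithium exchange (n-BuLi, THF, −78 °C) is fast enough to outrun benzylic deprotonation and gives the aryllithium [4-(benzyloxy)-2,3,5,6-tetramethoxyphenyl]lithium F4.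
- F4 is acylated with N-methoxy-N-methylacetamide to the symmetric ketone 1-[4-(benzyloxy)-2,3,5,6-tetramethoxyphenyl]ethanone F5.
- MgI2·OEt2 in toluene/Et2O with warming removes one of the two equivalent ortho-methyl groups by chelation and spares the para benzyl ether.

Step 1. Lithiation may be incomplete, and the liberated, very electron-rich phenol may be over-oxidised while peroxide is still present. The fallback keeps the phenol masked during the oxidation, sets out from 1 and comes back at 4. Rieche formylation (Cl2CHOMe, TiCl4, CH2Cl2, 0 °C) should give 2,3,5,6-tetramethoxybenzaldehyde F6. Baeyer–Villiger oxidation (mCPBA, CH2Cl2) gives 2,3,5,6-tetramethoxyphenyl formate F7. After the oxidant has been quenched, methanolysis (cat. K2CO3, MeOH, argon) releases the phenol.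

**Further compounds**
F1 | step 5 | 7-(benzyloxy)-4′,5,6,8-tetramethoxyflavanone (racemic) | COc1ccc(C2CC(=O)c3c(OC)c(OC)c(OCc4ccccc4)c(OC)c3O2)cc1
F2 | step 2 | 3-(benzyloxy)-1,2,4,5-tetramethoxybenzene | COc1cc(OC)c(OC)c(OCc2ccccc2)c1OC
F3 | step 2 | 1-(benzyloxy)-4-bromo-2,3,5,6-tetramethoxybenzene | COc1c(Br)c(OC)c(OC)c(OCc2ccccc2)c1OC
F4 | step 2 | [4-(benzyloxy)-2,3,5,6-tetramethoxyphenyl]lithium | [Li]c1c(OC)c(OC)c(OCc2ccccc2)c(OC)c1OC
F5 | step 2 | 1-[4-(benzyloxy)-2,3,5,6-tetramethoxyphenyl]ethanone | CC(=O)c1c(OC)c(OC)c(OCc2ccccc2)c(OC)c1OC
F6 | step 1 | 2,3,5,6-tetramethoxybenzaldehyde | O=Cc1c(OC)c(OC)cc(OC)c1OC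
F7 | step 1 | 2,3,5,6-tetramethoxyphenyl formate | O=COc1c(OC)c(OC)cc(OC)c1OC
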